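Red repeats the larch run, so I take its end from the reading at 2.50 d: 11.4% open intermediate. Amber keeps the same mixture 5.00 times as long on average, and yet I reckon its outlet at 13.4%, above red's reading.

| flask | substrate | partner | remark | time |
|---|---|---|---|---|
| larch | 0.52 M | 0.52 M | run made earlier |  |
| elm | 0.52 M | 0.26 M | run made earlier |  |
| birch | 0.52 M | 1 M | run made earlier |  |
| oak | 1 M | 0.52 M | run made earlier |  |
| grey | 0.52 M (fed, over 2.00 d) | 0.520 M | all but substrate at the start; substrate goes in evenly over 2.00 d, the run ends at 2.5 d | 2.5 d |
| violet | 0.52 M | 0.520 M | one stirred flow tank at steady state, fed with the mixture as stated, mean residence time 2.5 d |  |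
| red | 0.52 M | 0.520 M | everything together in a closed stirred flask, run for 2.5 d | 2.5 d |
| amber | 0.52 M | 0.520 M | one stirred flow tank at steady state, fed with the mixture as stated, mean residence time 12.5 d |  |

- larch (time / d: open intermediate / %, target / %): 0.500: 47.8, 21.1; 1.04: 27.7, 32.8; 1.67: 17.5, 41.6; 2.08: 13.9, 42.1; 2.50: 11.4, 46.0
- elm (time / h: open intermediate / %, target / %): 3.00: 81.8, 1.3; 10.0: 61.4, 10.3; 15.0: 50.4, 14.1; 25.0: 37.4, 19.0; 40.0: 24.7, 22.7
- birch (time / h: open intermediate / %, target / %): 8.00: 52.1, 31.6; 15.0: 31.7, 43.9; 20.0: 22.4, 52.0; 30.0: 13.1, 59.2; 40.0: 7.2, 61.5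
- oak (time / h: open intermediate / %, target / %): 8.00: 52.5, 14.7; 15.0: 33.2, 21.2; 20.0: 26.6, 23.7; 30.0: 18.0, 25.8; 40.0: 13.9, 28.1

(scatter of a reading: 1 percentage point)

* the set-up with the highest amount of open intermediate at the outlet or at the end, in percent of the substrate put in ("none" if the first two lie within 2 percentage points) (grey / violet / red / amber / none)
* amount of open intermediate at the outlet or at the end, in percent of the substrate put in, grey
* amount of open intermediate at the outlet or at the end, in percent of the substrate put in, violet
* amount of open intermediate at the outlet or at the end, in percent of the substrate put in, red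
* amount of open intermediate at the outlet or at the end, in percent of the substrate put in, amber

The two numbers go together once I write the tank's balance. Elm already shows 81.8% open intermediate at 3.00 h, far sooner than a stay of days, so I count the feed as open intermediate. I call λ the specific loss, the fraction of open intermediate that goes per day at a given [open intermediate]. Between the larch readings at 1.67 d and 2.50 d it reads 0.516 d⁻¹, and between 0.500 d and 1.67 d it reads 0.859 d⁻¹.

So the early λ, read at the higher [open intermediate], is larger than the late one, and I treat each as a pseudo-first-order constant, good at its own level. A tank runs at its outlet level, and feed equals loss there, so the outlet fraction is 1/(1 + λτ). I assume partner's different history matters little.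

| Flask | Larch level | λ | τ | Outlet |
|---|---|---|---|---|
| violet | 28.9% | 0.859 d⁻¹ | 2.5 d | 31.8% |
| amber | 14.1% | 0.516 d⁻¹ | 12.5 d | 13.4% |

Each outlet lands near the level its λ was read at. Grey needs stepping through, and I don't reckon it.

The forecast gives grey 29.5%, violet 33%, red 11.4% and amber 14.8%, with violet best, because “Feeding or back-mixing keeps I dilute, which limits the second-order loss.”

The flask gives grey 27.3%, violet 30.4%, red 10.9% and amber 14.2%, so violet stands highest.

    substrate → open intermediate (k = 0.820 h⁻¹)
    partner → second intermediate (k = 2.10 h⁻¹)
    open intermediate + second intermediate ⇌ target (K = 55.0 L mol⁻¹, k = 0.0670 L mol⁻¹ h⁻¹)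
    2 open intermediate → homo product (k = 0.0530 L mol⁻¹ h⁻¹)

Set back into the balance, the outlets ask for λ of 0.916 d⁻¹ in violet and 0.483 d⁻¹ in amber, against my 0.859 d⁻¹ and 0.516 d⁻¹ from larch. That λ puts the half-life of open intermediate in amber at 34.4 h, far longer than the 0.85 h of substrate by opening alone, and amber's substrate stands at 0.00211 M everywhere in the tank, 0.405% of the charge.

(All runs are calculated with made-up constants; noise was put on by code.)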